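**Plan**

1. Numbering used here: ring A (tetrahydrofuran) = O2, C1, C11a, C4a, C4; ring B (nine-membered) = C4a, C5, C6, C7, C8=C9, C10, C11, C11a; C3 = CH2O on C4; C12–C15 = dienyl on C4; C19 = exocyclic CH2 on C11.
2. Retrosynthetic cuts, in order: the C3 ester; C11=C19 (back to a C11 ketone); the ring B bond C4a–C5 (C5 radical + ring A enone); C9–C10 (acetylide + epoxide, then Z-reduction); the ring A alkene C4a=C11a (ring-closing metathesis) and O2–C1 (etherification).
3. Forward: a West fragment (C5–C9, carrying C7) and an East fragment (ring A with C3, C4, C10–C15) are made separately and joined at C9–C10; ring A exists first and ring B is closed last at C4a–C5.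
4. Enabling feature: with C11 as a ketone, the ring-fusion carbon C4a is the β-carbon of an enone inside ring A, so two electrophilic carbons (iodide carbon C5 and enone carbon C4a) can be joined through a radical. The (Z)-C8=C9 alkene and the planar enone bring the chain ends together, and the activating carbonyl is afterwards turned into the C11 methylidene.
5. Stereochemistry: C7 and C4 come from two Sharpless epoxidations (reagent control); C4a is induced by C4 during the ring closure; C11a is set by equilibration next to the C11 ketone (trans ring fusion).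

Key step: step 20

Remark: the target is read as the (4R,4aS,7S,11aR) isomer in this numbering, with rings A and B trans-fused; the acyl group is nonadecanoyl (19 carbons).

**Step 1**
Reactants: 1 4-{[tert-butyl(dimethyl)silyl]oxy}but-1-yne
Product: 3 (E)-5-{[tert-butyl(dimethyl)silyl]oxy}-3-methylpent-2-en-1-ol, via dimethyl(alkenyl)alane 2 (not isolated)
Conditions: AlMe3 (2 equiv), Cp2ZrCl2 (0.2 equiv), CH2Cl2, 0 °C to rt; then n-BuLi, (CH2O)n, THF, −78 °C to rt; then H2O
Reagents that add atoms: trimethylaluminium, C[Al](C)C; formaldehyde (from paraformaldehyde), C=O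
Why: Zirconium-catalysed Negishi carboalumination adds methyl and aluminium syn across the terminal alkyne (methyl to the internal carbon) and the alkenylalanate is hydroxymethylated with retention, which fixes the E alkene needed for the epoxidation.

**Step 2**
Reactants: 3 (E)-5-{[tert-butyl(dimethyl)silyl]oxy}-3-methylpent-2-en-1-ol
Product: 4 [(2S,3S)-3-(2-{[tert-butyl(dimethyl)silyl]oxy}ethyl)-3-methyloxiran-2-yl]methanol
Conditions: Ti(OiPr)4 (10 mol%), (2R,3R)-(+)-diethyl tartrate, t-BuOOH, 4 Å sieves, CH2Cl2, −20 °C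
Reagents that add atoms: tert-butyl hydroperoxide, CC(C)(C)OO
Why: Sharpless asymmetric epoxidation of an (E)-3-methylalk-2-en-1-ol, where the (2R,3R)-tartrate should give the (2S,3S)-epoxide as it does with geraniol, and this sets the future C7.

**Step 3**
Reactants: 4 [(2S,3S)-3-(2-{[tert-butyl(dimethyl)silyl]oxy}ethyl)-3-methyloxiran-2-yl]methanol
Product: 5 tert-butyl{2-[(2S,3R)-3-(chloromethyl)-2-methyloxiran-2-yl]ethoxy}dimethylsilane
Conditions: PPh3, CCl4, NaHCO3, reflux
Reagents that add atoms: carbon tetrachloride, ClC(Cl)(Cl)Cl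
Why: Appel chlorination of the primary alcohol under buffered conditions should leave the epoxide and both stereocentres intact.

**Step 4**
Reactants: 5 tert-butyl{2-[(2S,3R)-3-(chloromethyl)-2-methyloxiran-2-yl]ethoxy}dimethylsilane
Product: 6 (3S)-5-{[tert-butyl(dimethyl)silyl]oxy}-3-methylpent-1-yn-3-ol (West fragment)
Conditions: n-BuLi (3.5 equiv), THF, −40 °C; then H2O
Reagents that add atoms: none
Why: Base-induced double elimination of a 2,3-epoxy chloride to a propargylic alcohol (Takano–Yadav alkynol synthesis), in which the bond between the quaternary carbon and oxygen is never broken, so C7 keeps its configuration.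

**Step 5**
Reactants: 7 2-methylidenepropane-1,3-diol
Product: 8 2-({[tri(propan-2-yl)silyl]oxy}methyl)prop-2-en-1-ol
Conditions: NaH (1.0 equiv), THF, 0 °C; then i-Pr3SiCl (1.0 equiv), rt
Reagents that add atoms: chlorotri(propan-2-yl)silane, CC(C)[Si](Cl)(C(C)C)C(C)C
Why: Monosilylation of a symmetric diol through its monosodium alkoxide (McDougal conditions), the bulky silyl group being chosen because it migrates slowly in the later basic steps.

**Step 6**
Reactants: 8 2-({[tri(propan-2-yl)silyl]oxy}methyl)prop-2-en-1-ol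
Product: 9 [(2R)-2-({[tri(propan-2-yl)silyl]oxy}methyl)oxiran-2-yl]methanol
Conditions: Ti(OiPr)4 (10 mol%), (2S,3S)-(−)-diethyl tartrate, t-BuOOH, 4 Å sieves, CH2Cl2, −20 °C
Reagents that add atoms: tert-butyl hydroperoxide, CC(C)(C)OO
Why: Sharpless asymmetric epoxidation of a 2-substituted allylic alcohol, where the (2S,3S)-tartrate should give the (R)-epoxide and so set C4 (the epoxide oxygen becomes O2, the epoxide CH2 becomes C4a).

**Step 7**
Reactants: 9 [(2R)-2-({[tri(propan-2-yl)silyl]oxy}methyl)oxiran-2-yl]methanol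
Product: 10 (2R)-2-({[tri(propan-2-yl)silyl]oxy}methyl)oxirane-2-carbaldehyde
Conditions: Dess–Martin periodinane, NaHCO3, CH2Cl2, 0 °C to rt
Reagents that add atoms: none
Why: Buffered Dess–Martin oxidation of the primary alcohol gives an aldehyde without α-hydrogen, so the quaternary centre cannot epimerise.

**Step 8**
Reactants: 10 (2R)-2-({[tri(propan-2-yl)silyl]oxy}methyl)oxirane-2-carbaldehyde
Product: 11 (2E)-3-[(2R)-2-({[tri(propan-2-yl)silyl]oxy}methyl)oxiran-2-yl]prop-2-enal
Conditions: Ph3P=CHCHO (1.1 equiv), toluene, 70 °C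
Reagents that add atoms: (triphenylphosphoranylidene)acetaldehyde, O=CC=P(c1ccccc1)(c1ccccc1)c1ccccc1
Why: Wittig olefination with a stabilised ylide should give the E alkene (C12=C13) selectively.

**Step 9**
Reactants: 11 (2E)-3-[(2R)-2-({[tri(propan-2-yl)silyl]oxy}methyl)oxiran-2-yl]prop-2-enal
Product: 12 (2R)-2-[(1E)-4-methylpenta-1,3-dien-1-yl]-2-({[tri(propan-2-yl)silyl]oxy}methyl)oxirane
Conditions: isopropyltriphenylphosphonium iodide, n-BuLi, THF, −78 to 0 °C
Reagents that add atoms: isopropyltriphenylphosphonium iodide, CC(C)[P+](c1ccccc1)(c1ccccc1)c1ccccc1.[I-]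
Why: Wittig olefination with the unstabilised isopropylidene ylide adds 1,2 to the enal and creates no new geometric isomer because the new alkene carbon carries two methyl groups.

**Step 10**
Reactants: 12 (2R)-2-[(1E)-4-methylpenta-1,3-dien-1-yl]-2-({[tri(propan-2-yl)silyl]oxy}methyl)oxirane
Product: 13 (3S,4E)-7-methyl-3-({[tri(propan-2-yl)silyl]oxy}methyl)octa-1,4,6-trien-3-ol
Conditions: trimethylsulfonium iodide (3 equiv), n-BuLi (2.9 equiv), THF, −10 °C to rt; then H2O
Reagents that add atoms: trimethylsulfonium iodide, C[S+](C)C.[I-]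
Why: One-carbon homologation of an epoxide to an allylic alcohol with excess dimethylsulfonium methylide (attack at the unsubstituted epoxide carbon, then elimination of dimethyl sulfide), which leaves the C4–O bond and its configuration untouched.

**Step 11**
Reactants: 13 (3S,4E)-7-methyl-3-({[tri(propan-2-yl)silyl]oxy}methyl)octa-1,4,6-trien-3-ol; 14 3-chloro-2-(chloromethyl)prop-1-ene
Product: 15 2-(chloromethyl)prop-2-en-1-yl ether of 13 at the tertiary oxygen (S at the quaternary carbon)
Conditions: NaH, 14 (5 equiv), tetrabutylammonium iodide (cat.), THF–DMF, 0 °C to rt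
Reagents that add atoms: none
Why: Williamson etherification of the tertiary alkoxide with a reactive allylic chloride, used in excess to suppress double alkylation.

**Step 12**
Reactants: 15 2-(chloromethyl)prop-2-en-1-yl ether of 13
Product: 16 (2R)-4-(chloromethyl)-2-[(1E)-4-methylpenta-1,3-dien-1-yl]-2-({[tri(propan-2-yl)silyl]oxy}methyl)-2,5-dihydrofuran
Conditions: second-generation Grubbs catalyst RuCl2(=CHPh)(PCy3)(H2IMes) (5 mol%), CH2Cl2, 40 °C
Reagents that add atoms: none
Why: Ring-closing metathesis of the terminal vinyl group with the 1,1-disubstituted alkene closes five-membered ring A (alkene C4a=C11a) with loss of ethylene, while the internal dienyl alkenes can only give strained small rings.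

**Step 13**
Reactants: 16 (2R)-4-(chloromethyl)-2-[(1E)-4-methylpenta-1,3-dien-1-yl]-2-({[tri(propan-2-yl)silyl]oxy}methyl)-2,5-dihydrofuran
Product: 17 (5R)-5-[(1E)-4-methylpenta-1,3-dien-1-yl]-5-({[tri(propan-2-yl)silyl]oxy}methyl)-2,5-dihydrofuran-3-carbaldehyde
Conditions: N-methylmorpholine N-oxide (3 equiv), NaI (cat.), NaHCO3, MeCN, 40 °C
Reagents that add atoms: N-methylmorpholine N-oxide, C[N+]1([O-])CCOCC1
Why: N-oxide (Ganem-type Kornblum) oxidation of the allylic chloride, through the allylic iodide, gives the enal in which C11 is the aldehyde carbon.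

**Step 14**
Reactants: 17 (5R)-5-[(1E)-4-methylpenta-1,3-dien-1-yl]-5-({[tri(propan-2-yl)silyl]oxy}methyl)-2,5-dihydrofuran-3-carbaldehyde
Product: 18 (2R)-2-[(1E)-4-methylpenta-1,3-dien-1-yl]-4-(oxiran-2-yl)-2-({[tri(propan-2-yl)silyl]oxy}methyl)-2,5-dihydrofuran (East fragment, both epimers at the oxirane CH)
Conditions: trimethylsulfonium iodide, KN(SiMe3)2, THF, −20 to 0 °C
Reagents that add atoms: trimethylsulfonium iodide, C[S+](C)C.[I-]
Why: Corey–Chaykovsky epoxidation, the sulfonium ylide adding 1,2 to the enal, and the epimer mixture at C11 does not matter because C11 later becomes a ketone.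

**Step 15**
Reactants: 6 (3S)-5-{[tert-butyl(dimethyl)silyl]oxy}-3-methylpent-1-yn-3-ol; 18 East fragment epoxide
Product: 19 (5S)-7-{[tert-butyl(dimethyl)silyl]oxy}-5-methyl-1-[(5R)-5-[(1E)-4-methylpenta-1,3-dien-1-yl]-5-({[tri(propan-2-yl)silyl]oxy}methyl)-2,5-dihydrofuran-3-yl]hept-3-yne-1,5-diol (both C11 epimers)
Conditions: 6 (1.5 equiv), n-BuLi (3.0 equiv), THF, −78 to 0 °C; then 18, DMPU, 0 °C to rt; then H2O
Reagents that add atoms: none
Why: SN2 opening of the terminal epoxide at its CH2 carbon (C10) by the lithium acetylide of the alkynol dianion, run without a Lewis acid so that attack at the allylic epoxide carbon is disfavoured.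

**Step 16**
Reactants: 19 coupled alkynediol
Product: 20 (3Z,5S)-7-{[tert-butyl(dimethyl)silyl]oxy}-5-methyl-1-[(5R)-5-[(1E)-4-methylpenta-1,3-dien-1-yl]-5-({[tri(propan-2-yl)silyl]oxy}methyl)-2,5-dihydrofuran-3-yl]hept-3-ene-1,5-diol
Conditions: H2 (1 atm), Lindlar catalyst (Pd on CaCO3 poisoned with Pb(OAc)2), quinoline, EtOAc, rt
Reagents that add atoms: none
Why: Lindlar semi-hydrogenation delivers hydrogen syn to the alkyne and gives the (Z)-C8=C9 alkene, the poisoned catalyst sparing the alkenes and the diene.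

**Step 17**
Reactants: 20 (Z)-alkene bis-silyl ether
Product: 21 (3Z,5S)-1-[(5R)-5-(hydroxymethyl)-5-[(1E)-4-methylpenta-1,3-dien-1-yl]-2,5-dihydrofuran-3-yl]-5-methylhept-3-ene-1,5,7-triol
Conditions: Bu4NF (3 equiv), THF, rt
Reagents that add atoms: none
Why: Fluoride cleaves both silyl ethers, freeing the C5 hydroxyl for iodination and making the C3 arm on C4 small before the ring closure.

**Step 18**
Reactants: 21 tetraol
Product: 22 (3Z,5S)-1-[(5R)-5-(hydroxymethyl)-5-[(1E)-4-methylpenta-1,3-dien-1-yl]-2,5-dihydrofuran-3-yl]-7-iodo-5-methylhept-3-ene-1,5-diol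
Conditions: iodine, PPh3, imidazole (1.1 equiv each), THF, 0 °C
Reagents that add atoms: iodine, II
Why: Garegg–Samuelsson (Appel-type) iodination should select the unhindered primary C5 hydroxyl, because the C3 hydroxyl is neopentyl-like, the C11 hydroxyl is secondary and the C7 hydroxyl is tertiary.

**Step 19**
Reactants: 22 iodo triol
Product: 23 (3Z,5S)-5-hydroxy-1-[(5R)-5-(hydroxymethyl)-5-[(1E)-4-methylpenta-1,3-dien-1-yl]-2,5-dihydrofuran-3-yl]-7-iodo-5-methylhept-3-en-1-one
Conditions: MnO2 (activated, 20 equiv), CH2Cl2, rt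
Reagents that add atoms: none
Why: MnO2 oxidises only the allylic C11 hydroxyl to the ring A enone under neutral conditions, so the skipped (Z)-alkene is not drawn into conjugation.

**Step 20**
Reactants: 23 iodo enone
Product: 25 trans-fused ketone of rings A and B (4R,4aS,7S,11aS), via cis-fused C11a epimer 24 (not isolated)
Conditions: (Me3Si)3SiH (1.5 equiv) and AIBN (0.3 equiv) added over 10 h by syringe pump, benzene, 80 °C, 0.002 mol/L; then DBU (0.2 equiv), rt
Reagents that add atoms: none
Why: Proposed new method: the silyl radical abstracts iodine from C5 of 23, the nucleophilic primary radical adds to C4a (the β-carbon of the ring A enone) and the resulting C11a α-keto radical takes hydrogen from the silane and carries the chain, a union of two electrophilic carbons by radical polarity reversal whose closest known reaction type is the endo radical macrocyclisation of ω-iodoalkyl enones (and 8-endo radical cyclisations), not yet shown for a nine-membered carbocycle. Ring B closes in the 9-endo-trig mode onto the existing ring A. C4a is controlled by the C4 quaternary centre: the chain should bond on the face of the small free hydroxymethyl arm and away from the rigid dienyl arm, which is why both silyl groups are removed before this step. C11a is controlled thermodynamically, DBU equilibrating it next to the C11 ketone (24 to 25) to the trans ring fusion, in which the C4a–C11a torsion of the nine-membered ring is staggered; a β,γ-unsaturated ketone in a nine-membered ring is not expected to move into conjugation. The step needs ring closure to outrun reduction of the C5 radical by the silane and a 1,6-hydrogen shift from C10, and regioselective attack at C4a; the (Z)-C8=C9 alkene and the planar s-trans enone hold C5 near C4a, radical and acceptor are polarity-matched, C4a is the only unsubstituted acceptor carbon, and slow addition keeps the silane dilute. C7 and C4 are not touched.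

**Step 21**
Reactants: 25 trans-fused ketone
Product: 26 (4R,4aS,7S,11aR)-diol with the C11 methylidene (the target without its ester)
Conditions: Cp2TiMe2 (5 equiv), toluene–THF, 65 °C, dark
Reagents that add atoms: dimethyltitanocene, C[Ti](C)(C1C=CC=C1)C1C=CC=C1
Why: Petasis methylenation through Cp2Ti=CH2 is not basic, so the enolisable β,γ-unsaturated ketone and the C11a centre should survive, and excess reagent covers the two free hydroxyls.

**Step 22**
Reactants: 26 methylidene diol; 27 nonadecanoic acid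
Product: 28 target, [(1R,3aR,6Z,8S,10aS)-8-hydroxy-8-methyl-4-methylidene-1-[(1E)-4-methylpenta-1,3-dien-1-yl]-3,3a,4,5,8,9,10,10a-octahydro-1H-cyclonona[c]furan-1-yl]methyl nonadecanoate
Conditions: 27 (1.1 equiv), EDC hydrochloride, DMAP, CH2Cl2, 0 °C to rt
Reagents that add atoms: none
Why: Steglich esterification should acylate the primary C3 hydroxyl only, the tertiary allylic C7 hydroxyl being too hindered to react.

**Compound list**

1 | 4-{[tert-butyl(dimethyl)silyl]oxy}but-1-yne | C#CCCO[Si](C)(C)C(C)(C)C | starting material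
2 | dimethyl[(E)-4-{[tert-butyl(dimethyl)silyl]oxy}-2-methylbut-1-en-1-yl]alane (not isolated) | C[Al](C)/C=C(C)/CCO[Si](C)(C)C(C)(C)C | intermediate
3 | (E)-5-{[tert-butyl(dimethyl)silyl]oxy}-3-methylpent-2-en-1-ol | OC/C=C(C)/CCO[Si](C)(C)C(C)(C)C | intermediate
4 | [(2S,3S)-3-(2-{[tert-butyl(dimethyl)silyl]oxy}ethyl)-3-methyloxiran-2-yl]methanol | OC[C@@H]1O[C@@]1(C)CCO[Si](C)(C)C(C)(C)C | intermediate
5 | tert-butyl{2-[(2S,3R)-3-(chloromethyl)-2-methyloxiran-2-yl]ethoxy}dimethylsilane | ClC[C@@H]1O[C@@]1(C)CCO[Si](C)(C)C(C)(C)C | intermediate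
6 | (3S)-5-{[tert-butyl(dimethyl)silyl]oxy}-3-methylpent-1-yn-3-ol (West fragment) | C#C[C@@](C)(O)CCO[Si](C)(C)C(C)(C)C | intermediate
7 | 2-methylidenepropane-1,3-diol | C=C(CO)CO | starting material
8 | 2-({[tri(propan-2-yl)silyl]oxy}methyl)prop-2-en-1-ol | C=C(CO)CO[Si](C(C)C)(C(C)C)C(C)C | intermediate
9 | [(2R)-2-({[tri(propan-2-yl)silyl]oxy}methyl)oxiran-2-yl]methanol | C1O[C@@]1(CO)CO[Si](C(C)C)(C(C)C)C(C)C | intermediate
10 | (2R)-2-({[tri(propan-2-yl)silyl]oxy}methyl)oxirane-2-carbaldehyde | C1O[C@@]1(C=O)CO[Si](C(C)C)(C(C)C)C(C)C | intermediate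
11 | (2E)-3-[(2R)-2-({[tri(propan-2-yl)silyl]oxy}methyl)oxiran-2-yl]prop-2-enal | C1O[C@@]1(/C=C/C=O)CO[Si](C(C)C)(C(C)C)C(C)C | intermediate
12 | (2R)-2-[(1E)-4-methylpenta-1,3-dien-1-yl]-2-({[tri(propan-2-yl)silyl]oxy}methyl)oxirane | C1O[C@@]1(/C=C/C=C(C)C)CO[Si](C(C)C)(C(C)C)C(C)C | intermediate
13 | (3S,4E)-7-methyl-3-({[tri(propan-2-yl)silyl]oxy}methyl)octa-1,4,6-trien-3-ol | O[C@@](C=C)(/C=C/C=C(C)C)CO[Si](C(C)C)(C(C)C)C(C)C | intermediate
14 | 3-chloro-2-(chloromethyl)prop-1-ene | C=C(CCl)CCl | starting material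
15 | 2-(chloromethyl)prop-2-en-1-yl ether of 13 at the tertiary oxygen (S) | ClCC(=C)CO[C@@](C=C)(/C=C/C=C(C)C)CO[Si](C(C)C)(C(C)C)C(C)C | intermediate
16 | (2R)-4-(chloromethyl)-2-[(1E)-4-methylpenta-1,3-dien-1-yl]-2-({[tri(propan-2-yl)silyl]oxy}methyl)-2,5-dihydrofuran | ClCC1=C[C@](/C=C/C=C(C)C)(CO[Si](C(C)C)(C(C)C)C(C)C)OC1 | intermediate
17 | (5R)-5-[(1E)-4-methylpenta-1,3-dien-1-yl]-5-({[tri(propan-2-yl)silyl]oxy}methyl)-2,5-dihydrofuran-3-carbaldehyde | O=CC1=C[C@](/C=C/C=C(C)C)(CO[Si](C(C)C)(C(C)C)C(C)C)OC1 | intermediate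
18 | (2R)-2-[(1E)-4-methylpenta-1,3-dien-1-yl]-4-(oxiran-2-yl)-2-({[tri(propan-2-yl)silyl]oxy}methyl)-2,5-dihydrofuran, both oxirane epimers (East fragment) | C1OC1C2=C[C@](/C=C/C=C(C)C)(CO[Si](C(C)C)(C(C)C)C(C)C)OC2 | intermediate
19 | (5S)-7-{[tert-butyl(dimethyl)silyl]oxy}-5-methyl-1-[(5R)-5-[(1E)-4-methylpenta-1,3-dien-1-yl]-5-({[tri(propan-2-yl)silyl]oxy}methyl)-2,5-dihydrofuran-3-yl]hept-3-yne-1,5-diol, both C11 epimers | CC(C)(C)[Si](C)(C)OCC[C@](C)(O)C#CCC(O)C1=C[C@](/C=C/C=C(C)C)(CO[Si](C(C)C)(C(C)C)C(C)C)OC1 | intermediate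
20 | (3Z,5S)-7-{[tert-butyl(dimethyl)silyl]oxy}-5-methyl-1-[(5R)-5-[(1E)-4-methylpenta-1,3-dien-1-yl]-5-({[tri(propan-2-yl)silyl]oxy}methyl)-2,5-dihydrofuran-3-yl]hept-3-ene-1,5-diol | CC(C)(C)[Si](C)(C)OCC[C@](C)(O)/C=C\CC(O)C1=C[C@](/C=C/C=C(C)C)(CO[Si](C(C)C)(C(C)C)C(C)C)OC1 | intermediate
21 | (3Z,5S)-1-[(5R)-5-(hydroxymethyl)-5-[(1E)-4-methylpenta-1,3-dien-1-yl]-2,5-dihydrofuran-3-yl]-5-methylhept-3-ene-1,5,7-triol | OCC[C@](C)(O)/C=C\CC(O)C1=C[C@](/C=C/C=C(C)C)(CO)OC1 | intermediate
22 | (3Z,5S)-1-[(5R)-5-(hydroxymethyl)-5-[(1E)-4-methylpenta-1,3-dien-1-yl]-2,5-dihydrofuran-3-yl]-7-iodo-5-methylhept-3-ene-1,5-diol | ICC[C@](C)(O)/C=C\CC(O)C1=C[C@](/C=C/C=C(C)C)(CO)OC1 | intermediate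
23 | (3Z,5S)-5-hydroxy-1-[(5R)-5-(hydroxymethyl)-5-[(1E)-4-methylpenta-1,3-dien-1-yl]-2,5-dihydrofuran-3-yl]-7-iodo-5-methylhept-3-en-1-one | ICC[C@](C)(O)/C=C\CC(=O)C1=C[C@](/C=C/C=C(C)C)(CO)OC1 | intermediate
24 | cis-fused C11a epimer of 25, (4R,4aS,7S,11aR) (not isolated) | O=C1C/C=C\[C@@](C)(O)CC[C@H]2[C@@H]1CO[C@@]2(/C=C/C=C(C)C)CO | intermediate
25 | trans-fused ketone of rings A and B, (4R,4aS,7S,11aS): C11 ketone, (Z)-C8=C9, C7 with OH and CH3, C4 with CH2OH and the (E)-dienyl group | O=C1C/C=C\[C@@](C)(O)CC[C@H]2[C@H]1CO[C@@]2(/C=C/C=C(C)C)CO | intermediate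
26 | (4R,4aS,7S,11aR)-diol with the C11 methylidene (the target without its ester) | C=C1C/C=C\[C@@](C)(O)CC[C@H]2[C@H]1CO[C@@]2(/C=C/C=C(C)C)CO | intermediate
27 | nonadecanoic acid | OC(=O)CCCCCCCCCCCCCCCCCC | starting material
28 | [(1R,3aR,6Z,8S,10aS)-8-hydroxy-8-methyl-4-methylidene-1-[(1E)-4-methylpenta-1,3-dien-1-yl]-3,3a,4,5,8,9,10,10a-octahydro-1H-cyclonona[c]furan-1-yl]methyl nonadecanoate | C=C1C/C=C\[C@@](C)(O)CC[C@H]2[C@H]1CO[C@@]2(/C=C/C=C(C)C)COC(=O)CCCCCCCCCCCCCCCCCC | target

**Step count**

Total steps: 22. Longest linear sequence: 18 steps (steps 5 to 22); the West fragment takes 4 steps (steps 1 to 4).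

**Steps most likely to fail**

1. Step 20 (Proposed new method). What may go wrong: the C5 radical is reduced by the silane, or shifts to C10 by 1,6-hydrogen transfer, before the nine-membered ring closes; the chain may also bond to the wrong face of C4a, which is the weakest point of stereocontrol in the route. Fallback (polar, reversible ring closure with a removable nitro group; sets out from 23 and comes back at 25): the iodide of 23 is exchanged with AgNO2 in Et2O (Kornblum nitro synthesis) to give the primary nitro compound F1. Tetramethylguanidine (0.2 equiv) in MeCN at 0.002 mol/L closes ring B by intramolecular nitro-Michael addition of the C5 nitronate to C4a under thermodynamic control, equilibrating C11a at the same time, to give the nitro ketone F2. Radical denitration with Bu3SnH and AIBN in toluene at 110 °C (Ono–Tanner) then removes the nitro group and gives 25.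

2. Step 15. What may go wrong: loss of regiocontrol in the epoxide opening (attack at the allylic epoxide carbon or conjugate opening through C4a) and base-induced decomposition of the vinyl epoxide. Fallback (the West fragment becomes the nucleophile towards the aldehyde; sets out from 6 and 17 and comes back at 19, so that step 14 is not needed): the dilithio derivative of 6 is hydroxymethylated with paraformaldehyde to give the propargylic diol F3, whose primary hydroxyl is mesylated (MsCl, Et3N, CH2Cl2, −20 °C) to give the mesylate F4. Pd(OAc)2 and PPh3 (5 mol%) with InI in THF–HMPA convert F4 into an allenylindium reagent, which adds to enal 17 through its CH2 terminus (Marshall propargylation) and gives the homopropargylic alcohol 19.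

3. Step 21. What may go wrong: enolisation or alkene migration in the β,γ-unsaturated ketone, and consumption of the titanium reagent by the two free hydroxyls so that the hindered ketone stays unreacted. Fallback (two-stage Peterson olefination; sets out from 25 and comes back at 26): Me3SiCH2Li with CeCl3 (5 equiv) in THF at −78 °C adds to the ketone without enolising it and gives the β-hydroxysilane F5; KH in THF at rt then brings about syn-elimination and gives 26.

**Further compounds**

F1 | step 20 | (3Z,5S)-5-hydroxy-1-[(5R)-5-(hydroxymethyl)-5-[(1E)-4-methylpenta-1,3-dien-1-yl]-2,5-dihydrofuran-3-yl]-5-methyl-7-nitrohept-3-en-1-one | [O-][N+](=O)CC[C@](C)(O)/C=C\CC(=O)C1=C[C@](/C=C/C=C(C)C)(CO)OC1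
F2 | step 20 | 5-nitro derivative of 25 (nitro group on C5, either configuration) | O=C1C/C=C\[C@@](C)(O)CC([N+](=O)[O-])[C@H]2[C@H]1CO[C@@]2(/C=C/C=C(C)C)CO
F3 | step 15 | (4S)-6-{[tert-butyl(dimethyl)silyl]oxy}-4-methylhex-2-yne-1,4-diol | OCC#C[C@@](C)(O)CCO[Si](C)(C)C(C)(C)C
F4 | step 15 | (4S)-6-{[tert-butyl(dimethyl)silyl]oxy}-4-hydroxy-4-methylhex-2-yn-1-yl methanesulfonate | CS(=O)(=O)OCC#C[C@@](C)(O)CCO[Si](C)(C)C(C)(C)C
F5 | step 21 | adduct of 25 with a (trimethylsilyl)methyl group on C11 (C11 tertiary alcohol, either configuration) | C[Si](C)(C)CC1(O)C/C=C\[C@@](C)(O)CC[C@H]2[C@H]1CO[C@@]2(/C=C/C=C(C)C)CO
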